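**Plan**

- Retrosynthesis: the benzyl ether on O5 and the silyl ethers on O7, O3' and O4' come off last. Ring C is cut at O1–C2 and C2–C3 (cyclodehydration, Baker–Venkataraman aroyl shift), then the ester link to ring B and the C4–C4a bond (directed metalation, methoxyacetylation). Ring A is cut at C8–C8a, C6–C7 and C4a–C8a, and ring B at its C5'–prenyl bond (Stille coupling).
- Enabling feature: ring A is a phloroglucinol with oxygens on C5, C7 and C8a and the prenyl group on C8 between C7 and C8a. This pattern is the sum of a (1-alkoxyvinyl)ketene (C8a, C4a, C5, C6) and a silyloxyalkyne that carries the prenyl methylene (C8, C7).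
- Forward order: ring A is built first by benzannulation, which leaves a free hydroxyl only on C8a. C4a is then acylated, ring B is attached as an ester on O1, and ring C closes last.
- Stereochemistry: the target has no stereocentre and both prenyl alkenes end in two identical methyl groups, so nothing needs control. The two chiral intermediates are racemic and lose their centre in the step that forms them.

Key step: step 4

Remark: ring A atoms carry their flavone numbers from the benzannulation onward; ring B is carried as a bis(silyl ether) so that the prenyl groups meet acid only while every neighbouring phenol is capped and one fluoride treatment frees O7, O3' and O4' at the end.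

**Route**

Step 1
Reactants: 1 3-ethoxycyclobut-2-en-1-one; 2 benzyl alcohol
Product: 3 3-(benzyloxy)cyclobut-2-en-1-one
Conditions: PPTS (cat.), toluene, 45 °C, reduced pressure (removal of EtOH)
Reagents that add atoms: none
Why: Acid-catalysed addition–elimination at the β-carbon of the vinylogous ester (transetherification) should exchange ethoxy for benzyloxy, with removal of ethanol driving the equilibrium.

Step 2
Reactants: 4 4-methylpent-3-enoic acid
Product: 5 ethyl 4-methylpent-3-enoate
Conditions: EtI, K2CO3, DMF, rt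
Reagents that add atoms: iodoethane, CCI
Why: SN2 O-alkylation of the carboxylate should give the ester under conditions that avoid the acid-induced lactonisation to which this β,γ-unsaturated acid is prone.

Step 3
Reactants: 5 ethyl 4-methylpent-3-enoate
Product: 8 triisopropyl[(5-methylhex-4-en-1-yn-1-yl)oxy]silane, via dibromoketone enolate 6 (not isolated), via lithium ynolate 7 (not isolated)
Conditions: LiCHBr2 (from CH2Br2 and lithium 2,2,6,6-tetramethylpiperidide), THF, −78 °C; n-BuLi, −78 °C→rt; i-Pr3SiCl, −78 °C→rt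
Reagents that add atoms: dibromomethane, BrCBr; chlorotriisopropylsilane, CC(C)[Si](Cl)(C(C)C)C(C)C
Why: Kowalski ester homologation, in which dibromomethyllithium adds to the ester, bromine–lithium exchange on enolate 6 triggers a 1,2-shift of the prenyl group to ynolate 7, and the bulky silyl chloride traps the ynolate on oxygen.

Step 4
Reactants: 3 3-(benzyloxy)cyclobut-2-en-1-one; 8 triisopropyl[(5-methylhex-4-en-1-yn-1-yl)oxy]silane
Product: 13 5-(benzyloxy)-2-(3-methylbut-2-en-1-yl)-3-[(triisopropylsilyl)oxy]phenol, via vinylketene 9 (not isolated), via vinylcyclobutenone 10 (not isolated), via dienylketene 11 (not isolated), via cyclohexadienone 12 (not isolated)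
Conditions: 8 (1.2 equiv), toluene, 80→110 °C, sealed tube
Reagents that add atoms: none
Why: Heating should open cyclobutenone 3 by a 4π electrocyclic reaction to vinylketene 9, whose ketene carbon is attacked by the prenyl-bearing carbon of alkyne 8 in a [2+2] cycloaddition that gives vinylcyclobutenone 10. A second 4π opening gives dienylketene 11, and ring A closes by a 6π electrocyclisation that joins the ketene carbon (C8a) to the terminal methylene (C4a); cyclohexadienone 12 then tautomerises to phenol 13. This is the Danheiser benzannulation in its siloxyalkyne form, here fed by a vinylogous-ester cyclobutenone. No stereocentre is created, because the sp3 centre of 10 and the alkene geometry of 11 vanish on aromatisation. The step needs one regiochemical outcome, prenyl ortho and silyloxy meta to the new hydroxyl, and the silyloxy oxygen secures it by making the prenyl-bearing alkyne carbon the nucleophilic terminus that bonds to the electrophilic ketene carbon. The free hydroxyl therefore appears only on C8a, while O5 and O7 arrive as a benzyl and a silyl ether and C4a is the only unsubstituted carbon ortho to the hydroxyl.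

Step 5
Reactants: 13 5-(benzyloxy)-2-(3-methylbut-2-en-1-yl)-3-[(triisopropylsilyl)oxy]phenol
Product: 14 [5-(benzyloxy)-3-(methoxymethoxy)-2-(3-methylbut-2-en-1-yl)phenoxy]triisopropylsilane
Conditions: MOMCl, i-Pr2NEt, CH2Cl2, 0 °C→rt
Reagents that add atoms: chloromethyl methyl ether, COCCl
Why: Williamson-type O-alkylation of the phenol should install an acetal that masks O1 and serves as the directing group for the following metalation.

Step 6
Reactants: 14 [5-(benzyloxy)-3-(methoxymethoxy)-2-(3-methylbut-2-en-1-yl)phenoxy]triisopropylsilane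
Product: 16 1-[6-(benzyloxy)-2-(methoxymethoxy)-3-(3-methylbut-2-en-1-yl)-4-[(triisopropylsilyl)oxy]phenyl]-2-methoxyethan-1-one, via aryllithium 15 (not isolated)
Conditions: n-BuLi, TMEDA, THF, −20→0 °C; MeOCH2C(O)N(OMe)Me, −78 °C→rt; aq NH4Cl
Reagents that add atoms: N,2-dimethoxy-N-methylacetamide, COCC(=O)N(C)OC
Why: Directed ortho-metalation should occur at C4a, the only ring hydrogen flanked by two coordinating ether oxygens (the acetal on C8a and the benzyl ether on C5) rather than by the bulky silyl ether, and the Weinreb amide should acylate aryllithium 15 once without over-addition.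

Step 7
Reactants: 16 1-[6-(benzyloxy)-2-(methoxymethoxy)-3-(3-methylbut-2-en-1-yl)-4-[(triisopropylsilyl)oxy]phenyl]-2-methoxyethan-1-one
Product: 17 1-[6-(benzyloxy)-2-hydroxy-3-(3-methylbut-2-en-1-yl)-4-[(triisopropylsilyl)oxy]phenyl]-2-methoxyethan-1-one
Conditions: HCl (cat.), MeOH–THF, rt
Reagents that add atoms: none
Why: Acid-catalysed acetal methanolysis should remove the methoxymethyl group ortho to the ketone under conditions mild enough to spare the benzyl ether, the aryl silyl ether and the prenyl group, the freed phenol being held in a hydrogen bond to the carbonyl.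

Step 8
Reactants: 18 3-bromo-4,5-dihydroxybenzaldehyde
Product: 19 3-bromo-4,5-bis[(tert-butyldimethylsilyl)oxy]benzaldehyde
Conditions: TBSCl, imidazole, DMF, rt
Reagents that add atoms: tert-butyl(chloro)dimethylsilane, CC(C)(C)[Si](C)(C)Cl
Why: Imidazole-promoted silylation of both phenols is a standard protection and should proceed without touching the aldehyde or the bromide.

Step 9
Reactants: 19 3-bromo-4,5-bis[(tert-butyldimethylsilyl)oxy]benzaldehyde
Product: 20 3,4-bis[(tert-butyldimethylsilyl)oxy]-5-(3-methylbut-2-en-1-yl)benzaldehyde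
Conditions: Bu3SnCH2CH=CMe2, Pd(PPh3)4 (5 mol %), 1,4-dioxane, 100 °C
Reagents that add atoms: tributyl(3-methylbut-2-en-1-yl)stannane, CCCC[Sn](CCCC)(CCCC)CC=C(C)C
Why: Stille cross-coupling (oxidative addition of zerovalent palladium into the aryl bromide, transmetalation, reductive elimination at the unsubstituted allyl terminus) should give the linear prenyl arene under neutral conditions that spare the silyl ethers and the aldehyde.

Step 10
Reactants: 20 3,4-bis[(tert-butyldimethylsilyl)oxy]-5-(3-methylbut-2-en-1-yl)benzaldehyde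
Product: 21 3,4-bis[(tert-butyldimethylsilyl)oxy]-5-(3-methylbut-2-en-1-yl)benzoic acid
Conditions: NaClO2, NaH2PO4, 2-methylbut-2-ene (excess), t-BuOH–H2O, rt
Reagents that add atoms: sodium chlorite, [Na+].[O-]Cl=O
Why: Pinnick oxidation should convert the aldehyde to the acid while the large excess of 2-methylbut-2-ene scavenges the hypochlorous acid by-product before it can attack the prenyl alkene.

Step 11
Reactants: 17 1-[6-(benzyloxy)-2-hydroxy-3-(3-methylbut-2-en-1-yl)-4-[(triisopropylsilyl)oxy]phenyl]-2-methoxyethan-1-one; 21 3,4-bis[(tert-butyldimethylsilyl)oxy]-5-(3-methylbut-2-en-1-yl)benzoic acid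
Product: 22 3-(benzyloxy)-2-(methoxyacetyl)-6-(3-methylbut-2-en-1-yl)-5-[(triisopropylsilyl)oxy]phenyl 3,4-bis[(tert-butyldimethylsilyl)oxy]-5-(3-methylbut-2-en-1-yl)benzoate
Conditions: DCC, DMAP, CH2Cl2, rt
Reagents that add atoms: none
Why: Steglich esterification, in which the carbodiimide activates acid 21 and DMAP transfers the aroyl group to the hindered, hydrogen-bonded phenol on C8a, the only free hydroxyl in either partner.

Step 12
Reactants: 22 3-(benzyloxy)-2-(methoxyacetyl)-6-(3-methylbut-2-en-1-yl)-5-[(triisopropylsilyl)oxy]phenyl 3,4-bis[(tert-butyldimethylsilyl)oxy]-5-(3-methylbut-2-en-1-yl)benzoate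
Product: 24 5-(benzyloxy)-2-{3,4-bis[(tert-butyldimethylsilyl)oxy]-5-(3-methylbut-2-en-1-yl)phenyl}-3-methoxy-8-(3-methylbut-2-en-1-yl)-7-[(triisopropylsilyl)oxy]-4H-chromen-4-one, via diketone 23 (not isolated)
Conditions: LiN(SiMe3)2, THF, −78→0 °C; AcOH; then p-TsOH·H2O (cat.), toluene, 60 °C
Reagents that add atoms: none
Why: Baker–Venkataraman rearrangement followed by acid-catalysed cyclodehydration, in which the ketone enolate takes the aroyl group from the neighbouring ester oxygen to give diketone 23 and the freed C8a phenol then adds to the new carbonyl and loses water, closing ring C with the methoxy group on C3 while O5 stays benzylated and cannot compete.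

Step 13
Reactants: 24 5-(benzyloxy)-2-{3,4-bis[(tert-butyldimethylsilyl)oxy]-5-(3-methylbut-2-en-1-yl)phenyl}-3-methoxy-8-(3-methylbut-2-en-1-yl)-7-[(triisopropylsilyl)oxy]-4H-chromen-4-one
Product: 25 2-{3,4-bis[(tert-butyldimethylsilyl)oxy]-5-(3-methylbut-2-en-1-yl)phenyl}-5-hydroxy-3-methoxy-8-(3-methylbut-2-en-1-yl)-7-[(triisopropylsilyl)oxy]-4H-chromen-4-one
Conditions: MgBr2·OEt2, toluene–Et2O, 40 °C; then 1 M HCl
Reagents that add atoms: none
Why: Chelation-assisted ether cleavage, in which magnesium held between the C4 carbonyl and the peri O5 activates only this benzyl ether for SN2 attack by bromide, a neutral dealkylation that should leave the prenyl alkenes, the C3 methyl ether and the silyl ethers alone.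

Step 14
Reactants: 25 2-{3,4-bis[(tert-butyldimethylsilyl)oxy]-5-(3-methylbut-2-en-1-yl)phenyl}-5-hydroxy-3-methoxy-8-(3-methylbut-2-en-1-yl)-7-[(triisopropylsilyl)oxy]-4H-chromen-4-one
Product: 26 5,7-dihydroxy-2-[3,4-dihydroxy-5-(3-methylbut-2-en-1-yl)phenyl]-3-methoxy-8-(3-methylbut-2-en-1-yl)-4H-chromen-4-one
Conditions: Bu4NF, AcOH, THF, 0 °C→rt
Reagents that add atoms: none
Why: Fluoride-induced cleavage of the three aryl silyl ethers, buffered with acetic acid, should free O7, O3' and O4' without exposing the polyphenol to strong base or the prenyl groups to strong acid.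

**Compound list**

1 | 3-ethoxycyclobut-2-en-1-one | CCOC1=CC(=O)C1 | starting material
2 | benzyl alcohol | OCc1ccccc1 | starting material
3 | 3-(benzyloxy)cyclobut-2-en-1-one | O=C1CC(OCc2ccccc2)=C1 | intermediate
4 | 4-methylpent-3-enoic acid | CC(C)=CCC(=O)O | starting material
5 | ethyl 4-methylpent-3-enoate | CCOC(=O)CC=C(C)C | intermediate
6 | lithium 1,1-dibromo-5-methylhexa-1,4-dien-2-olate (dibromoketone enolate) | [Li+].[O-]C(CC=C(C)C)=C(Br)Br | intermediate
7 | lithium 5-methylhex-4-en-1-yn-1-olate (lithium ynolate) | [Li+].[O-]C#CCC=C(C)C | intermediate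
8 | triisopropyl[(5-methylhex-4-en-1-yn-1-yl)oxy]silane | CC(C)=CCC#CO[Si](C(C)C)(C(C)C)C(C)C | intermediate
9 | 3-(benzyloxy)buta-1,3-dien-1-one (vinylketene) | O=C=CC(=C)OCc1ccccc1 | intermediate
10 | rac-4-[1-(benzyloxy)ethenyl]-2-(3-methylbut-2-en-1-yl)-3-[(triisopropylsilyl)oxy]cyclobut-2-en-1-one (vinylcyclobutenone, racemic) | O=C1C(CC=C(C)C)=C(O[Si](C(C)C)(C(C)C)C(C)C)C1C(=C)OCc1ccccc1 | intermediate
11 | (3E)-5-(benzyloxy)-2-(3-methylbut-2-en-1-yl)-3-[(triisopropylsilyl)oxy]hexa-1,3,5-trien-1-one (dienylketene) | O=C=C(CC=C(C)C)/C(O[Si](C(C)C)(C(C)C)C(C)C)=C\C(=C)OCc1ccccc1 | intermediate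
12 | 5-(benzyloxy)-2-(3-methylbut-2-en-1-yl)-3-[(triisopropylsilyl)oxy]cyclohexa-2,4-dien-1-one (cyclohexadienone) | O=C1CC(OCc2ccccc2)=CC(O[Si](C(C)C)(C(C)C)C(C)C)=C1CC=C(C)C | intermediate
13 | 5-(benzyloxy)-2-(3-methylbut-2-en-1-yl)-3-[(triisopropylsilyl)oxy]phenol | Oc1cc(OCc2ccccc2)cc(O[Si](C(C)C)(C(C)C)C(C)C)c1CC=C(C)C | intermediate
14 | [5-(benzyloxy)-3-(methoxymethoxy)-2-(3-methylbut-2-en-1-yl)phenoxy]triisopropylsilane | COCOc1cc(OCc2ccccc2)cc(O[Si](C(C)C)(C(C)C)C(C)C)c1CC=C(C)C | intermediate
15 | [6-(benzyloxy)-2-(methoxymethoxy)-3-(3-methylbut-2-en-1-yl)-4-[(triisopropylsilyl)oxy]phenyl]lithium (aryllithium) | COCOc1c([Li])c(OCc2ccccc2)cc(O[Si](C(C)C)(C(C)C)C(C)C)c1CC=C(C)C | intermediate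
16 | 1-[6-(benzyloxy)-2-(methoxymethoxy)-3-(3-methylbut-2-en-1-yl)-4-[(triisopropylsilyl)oxy]phenyl]-2-methoxyethan-1-one | COCOc1c(C(=O)COC)c(OCc2ccccc2)cc(O[Si](C(C)C)(C(C)C)C(C)C)c1CC=C(C)C | intermediate
17 | 1-[6-(benzyloxy)-2-hydroxy-3-(3-methylbut-2-en-1-yl)-4-[(triisopropylsilyl)oxy]phenyl]-2-methoxyethan-1-one | Oc1c(C(=O)COC)c(OCc2ccccc2)cc(O[Si](C(C)C)(C(C)C)C(C)C)c1CC=C(C)C | intermediate
18 | 3-bromo-4,5-dihydroxybenzaldehyde | O=Cc1cc(O)c(O)c(Br)c1 | starting material
19 | 3-bromo-4,5-bis[(tert-butyldimethylsilyl)oxy]benzaldehyde | O=Cc1cc(O[Si](C)(C)C(C)(C)C)c(O[Si](C)(C)C(C)(C)C)c(Br)c1 | intermediate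
20 | 3,4-bis[(tert-butyldimethylsilyl)oxy]-5-(3-methylbut-2-en-1-yl)benzaldehyde | O=Cc1cc(O[Si](C)(C)C(C)(C)C)c(O[Si](C)(C)C(C)(C)C)c(CC=C(C)C)c1 | intermediate
21 | 3,4-bis[(tert-butyldimethylsilyl)oxy]-5-(3-methylbut-2-en-1-yl)benzoic acid | OC(=O)c1cc(O[Si](C)(C)C(C)(C)C)c(O[Si](C)(C)C(C)(C)C)c(CC=C(C)C)c1 | intermediate
22 | 3-(benzyloxy)-2-(methoxyacetyl)-6-(3-methylbut-2-en-1-yl)-5-[(triisopropylsilyl)oxy]phenyl 3,4-bis[(tert-butyldimethylsilyl)oxy]-5-(3-methylbut-2-en-1-yl)benzoate | COCC(=O)c1c(OC(=O)c2cc(O[Si](C)(C)C(C)(C)C)c(O[Si](C)(C)C(C)(C)C)c(CC=C(C)C)c2)c(CC=C(C)C)c(O[Si](C(C)C)(C(C)C)C(C)C)cc1OCc1ccccc1 | intermediate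
23 | rac-1-[6-(benzyloxy)-2-hydroxy-3-(3-methylbut-2-en-1-yl)-4-[(triisopropylsilyl)oxy]phenyl]-3-{3,4-bis[(tert-butyldimethylsilyl)oxy]-5-(3-methylbut-2-en-1-yl)phenyl}-2-methoxypropane-1,3-dione (diketone, racemic and configurationally labile) | COC(C(=O)c1cc(O[Si](C)(C)C(C)(C)C)c(O[Si](C)(C)C(C)(C)C)c(CC=C(C)C)c1)C(=O)c1c(O)c(CC=C(C)C)c(O[Si](C(C)C)(C(C)C)C(C)C)cc1OCc1ccccc1 | intermediate
24 | 5-(benzyloxy)-2-{3,4-bis[(tert-butyldimethylsilyl)oxy]-5-(3-methylbut-2-en-1-yl)phenyl}-3-methoxy-8-(3-methylbut-2-en-1-yl)-7-[(triisopropylsilyl)oxy]-4H-chromen-4-one | COc1c(-c2cc(O[Si](C)(C)C(C)(C)C)c(O[Si](C)(C)C(C)(C)C)c(CC=C(C)C)c2)oc2c(CC=C(C)C)c(O[Si](C(C)C)(C(C)C)C(C)C)cc(OCc3ccccc3)c2c1=O | intermediate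
25 | 2-{3,4-bis[(tert-butyldimethylsilyl)oxy]-5-(3-methylbut-2-en-1-yl)phenyl}-5-hydroxy-3-methoxy-8-(3-methylbut-2-en-1-yl)-7-[(triisopropylsilyl)oxy]-4H-chromen-4-one | COc1c(-c2cc(O[Si](C)(C)C(C)(C)C)c(O[Si](C)(C)C(C)(C)C)c(CC=C(C)C)c2)oc2c(CC=C(C)C)c(O[Si](C(C)C)(C(C)C)C(C)C)cc(O)c2c1=O | intermediate
26 | 5,7-dihydroxy-2-[3,4-dihydroxy-5-(3-methylbut-2-en-1-yl)phenyl]-3-methoxy-8-(3-methylbut-2-en-1-yl)-4H-chromen-4-one (5,7,3',4'-tetrahydroxy-3-methoxy-8,5'-diprenylflavone) | COc1c(-c2cc(O)c(O)c(CC=C(C)C)c2)oc2c(CC=C(C)C)c(O)cc(O)c2c1=O | target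

**Step count**

Total: 14 steps. Longest linear sequence: 10 steps (steps 2, 3, 4, 5, 6, 7, 11, 12, 13, 14, from acid 4 to target 26). Step 1 and steps 8–10 are side branches that join at steps 4 and 11.

**Steps most likely to fail**

Step 4. The alkoxy group stabilises cyclobutenone 3 as a vinylogous ester, so its 4π opening may be slow. At the temperature then needed, thermal isomerisation of siloxyalkyne 8 to a silylketene and acylation of the product phenol by unreacted ketene could outrun the cycloaddition. The fallback reaches the same vinylketene without a cyclobutenone and below the temperature at which 8 suffers. Benzyl alcohol 2 would be added to ethyl but-2-ynoate under PMe3 catalysis to give ethyl (E)-3-(benzyloxy)but-2-enoate F1. Saponification (LiOH, THF–H2O) would give (E)-3-(benzyloxy)but-2-enoic acid F2, and oxalyl chloride would convert it into (E)-3-(benzyloxy)but-2-enoyl chloride F3. Slow addition of F3 to Et3N and alkyne 8 in toluene at room temperature should effect 1,4-dehydrochlorination to vinylketene 9, which is trapped as 10 and carried on to phenol 13 by warming to 80 °C. This fallback sets out from 2 and rejoins the route at 9; the same three ring bonds are formed.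

Step 6. n-BuLi may abstract a proton from the benzylic ether methylene (followed by Wittig rearrangement) or from the benzylic and allylic prenyl methylene instead of from C4a, and the aryllithium may enolise the Weinreb amide instead of adding to it. The fallback avoids organolithium bases on the arene and needs no protecting group on O1. Phenol 13 would be formylated at its only free ortho position with MgCl2, Et3N and paraformaldehyde in MeCN (magnesium-mediated ortho-formylation) to give 6-(benzyloxy)-2-hydroxy-3-(3-methylbut-2-en-1-yl)-4-[(triisopropylsilyl)oxy]benzaldehyde F4. Addition of methoxymethyllithium (from Bu3SnCH2OMe and n-BuLi, THF, −78 °C) would give rac-1-[6-(benzyloxy)-2-hydroxy-3-(3-methylbut-2-en-1-yl)-4-[(triisopropylsilyl)oxy]phenyl]-2-methoxyethan-1-ol F5. Oxidation of the benzylic alcohol with MnO2 in CH2Cl2 would give ketone 17. This fallback sets out from 13 and rejoins the route at 17, so steps 5 and 7 fall away.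

Step 13. The magnesium chelate may activate the benzyl ether too weakly, so that dealkylation stalls, and forcing the reaction may strip silyl groups. The fallback replaces Lewis-acid dealkylation by reductive C–O cleavage: catalytic transfer hydrogenolysis of 24 with palladium on carbon and cyclohexa-1,4-diene in ethyl acetate at room temperature. It relies on aryl benzyl ethers being cleaved much faster than trisubstituted alkenes are reduced under hydrogen-transfer conditions. It sets out from 24 and rejoins the route at 25, and it makes no new compound (F0).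

**Further compounds**

F1 | step 4 | ethyl (E)-3-(benzyloxy)but-2-enoate | CCOC(=O)/C=C(\C)OCc1ccccc1
F2 | step 4 | (E)-3-(benzyloxy)but-2-enoic acid | OC(=O)/C=C(\C)OCc1ccccc1
F3 | step 4 | (E)-3-(benzyloxy)but-2-enoyl chloride | ClC(=O)/C=C(\C)OCc1ccccc1
F4 | step 6 | 6-(benzyloxy)-2-hydroxy-3-(3-methylbut-2-en-1-yl)-4-[(triisopropylsilyl)oxy]benzaldehyde | O=Cc1c(O)c(CC=C(C)C)c(O[Si](C(C)C)(C(C)C)C(C)C)cc1OCc1ccccc1
F5 | step 6 | rac-1-[6-(benzyloxy)-2-hydroxy-3-(3-methylbut-2-en-1-yl)-4-[(triisopropylsilyl)oxy]phenyl]-2-methoxyethan-1-ol | COCC(O)c1c(O)c(CC=C(C)C)c(O[Si](C(C)C)(C(C)C)C(C)C)cc1OCc1ccccc1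
F0 | step 13 | none | none
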